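**Plan**

- Ring A is a 4-alkoxyphenol: O1 sits on C8a, para to the C6 hydroxyl, and C4 sits on the neighbouring C4a. This is the pattern left by a dienone–phenol shift, so the C4–C4a and O1–C8a bonds are cut together. The cut leads back, through a spiro p-quinol ether with C4 and O1 both on C8a, to an open (S)-2,3-diarylpropan-1-ol whose benzylic CH2 is para to the phenol.
- The ring B quinone is taken back to its hydroquinone, so one oxidant makes the quinone and triggers the ring closure. The diarylpropanol is cut at C3–C4 into a ring B arylacetyl imide and a ring A benzylic bromide.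
- Both aryl units come from one aldehyde, 4-(benzyloxy)-2,3-dimethoxybenzaldehyde: reduction and bromination for ring A; Dakin oxidation, benzylation, bromination and palladium α-arylation for ring B.
- Forward: the chain is joined first (steps 11–12), the benzyl groups are removed (step 13), and in the last step ring B becomes the quinone while the dihydropyran ring arises by spiro-etherification and ring expansion.
- Stereochemistry: C3 (S) is set in step 11 by the (S)-4-benzyloxazolidin-2-one auxiliary and is a spectator afterwards.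

Key step: step 14

Remark: chroman numbering is used (O1, C2, C3, C4, C4a, C5–C8, C8a; ring A is the benzo ring, ring B the quinone ring with primed atoms). Reagent 10 is assumed to be bought as a solution.

**Step 1**
Reactants: 1 2,3,4-trihydroxybenzaldehyde
Product: 2 4-(benzyloxy)-2,3-dihydroxybenzaldehyde
Conditions: BnBr (1.0 equiv), NaHCO3, NaI (cat.), DMF, 40 °C
Reagents that add atoms: benzyl bromide BrCc1ccccc1
Why: The 4-hydroxyl (para to the formyl group) is the most acidic and the only one ionized by NaHCO3, while the 2-hydroxyl is hydrogen-bonded to the aldehyde, so this Williamson etherification should be selective for O4.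

**Step 2**
Reactants: 2 4-(benzyloxy)-2,3-dihydroxybenzaldehyde
Product: 3 4-(benzyloxy)-2,3-dimethoxybenzaldehyde
Conditions: MeI (excess), K2CO3, DMF, 40 °C
Reagents that add atoms: iodomethane CI
Why: Exhaustive Williamson methylation of the two remaining phenols; the benzyl ether and aldehyde are inert.

**Step 3**
Reactants: 3 4-(benzyloxy)-2,3-dimethoxybenzaldehyde
Product: 4 [4-(benzyloxy)-2,3-dimethoxyphenyl]methanol
Conditions: NaBH4, MeOH/THF, 0 °C
Reagents that add atoms: none
Why: Borohydride reduction of an aryl aldehyde to the benzylic alcohol.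

**Step 4**
Reactants: 4 [4-(benzyloxy)-2,3-dimethoxyphenyl]methanol
Product: 5 1-(benzyloxy)-4-(bromomethyl)-2,3-dimethoxybenzene
Conditions: PBr3 (0.4 equiv), Et2O, 0 °C; used crude
Reagents that add atoms: phosphorus tribromide BrP(Br)Br
Why: Bromination of a benzylic alcohol through its phosphite ester; the electron-rich bromide ionizes easily and is therefore carried on without purification.

**Step 5**
Reactants: 3 4-(benzyloxy)-2,3-dimethoxybenzaldehyde
Product: 7 4-(benzyloxy)-2,3-dimethoxyphenol, via aryl formate 6 (not isolated)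
Conditions: mCPBA, CH2Cl2, rt; then K2CO3 (cat.), MeOH, rt
Reagents that add atoms: mCPBA OOC(=O)c1cccc(Cl)c1
Why: Dakin-type Baeyer–Villiger oxidation, in which the electron-rich aryl group migrates to give the formate, followed by methanolysis to the phenol.

**Step 6**
Reactants: 7 4-(benzyloxy)-2,3-dimethoxyphenol
Product: 8 1,4-bis(benzyloxy)-2,3-dimethoxybenzene
Conditions: BnBr, K2CO3, DMF, rt
Reagents that add atoms: benzyl bromide BrCc1ccccc1
Why: Williamson benzylation gives a symmetric diether, so the next substitution has only one possible site.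

**Step 7**
Reactants: 8 1,4-bis(benzyloxy)-2,3-dimethoxybenzene
Product: 9 1,4-bis(benzyloxy)-5-bromo-2,3-dimethoxybenzene
Conditions: NBS (1.0 equiv), MeCN, 0 °C to rt, dark
Reagents that add atoms: N-bromosuccinimide O=C1CCC(=O)N1Br
Why: Electrophilic aromatic bromination of a tetraalkoxybenzene whose two free positions are equivalent; polar conditions avoid radical bromination of the benzyl groups.

**Step 8**
Reactants: 9 1,4-bis(benzyloxy)-5-bromo-2,3-dimethoxybenzene; 10 (2-tert-butoxy-2-oxoethyl)zinc bromide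
Product: 11 tert-butyl 2-[2,5-bis(benzyloxy)-3,4-dimethoxyphenyl]acetate
Conditions: Pd(dba)2 (2 mol %), P(t-Bu)3 (2 mol %), THF, rt to 50 °C
Reagents that add atoms: none
Why: Palladium-catalysed α-arylation of a Reformatsky reagent (Negishi-type coupling of a zinc ester enolate), which tolerates electron-rich ortho-alkoxy aryl bromides; the tert-butyl ester suppresses Claisen self-condensation.

**Step 9**
Reactants: 11 tert-butyl 2-[2,5-bis(benzyloxy)-3,4-dimethoxyphenyl]acetate
Product: 12 2-[2,5-bis(benzyloxy)-3,4-dimethoxyphenyl]acetic acid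
Conditions: CF3CO2H/CH2Cl2, 0 °C to rt
Reagents that add atoms: none
Why: Acidolysis of a tert-butyl ester with loss of isobutene; aryl benzyl and methyl ethers should survive the brief exposure.

**Step 10**
Reactants: 12 2-[2,5-bis(benzyloxy)-3,4-dimethoxyphenyl]acetic acid; 13 (S)-4-benzyloxazolidin-2-one
Product: 15 (S)-4-benzyl-3-{2-[2,5-bis(benzyloxy)-3,4-dimethoxyphenyl]acetyl}oxazolidin-2-one, via mixed pivalic anhydride 14 (not isolated)
Conditions: t-BuCOCl, Et3N, THF, −20 °C; then 13, LiCl, −20 °C to rt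
Reagents that add atoms: none
Why: N-acylation of the Evans auxiliary through the mixed pivalic anhydride, which is attacked at the less hindered arylacetyl carbonyl.

**Step 11**
Reactants: 15 (S)-4-benzyl-3-{2-[2,5-bis(benzyloxy)-3,4-dimethoxyphenyl]acetyl}oxazolidin-2-one; 5 1-(benzyloxy)-4-(bromomethyl)-2,3-dimethoxybenzene
Product: 17 (S)-4-benzyl-3-{(S)-2-[2,5-bis(benzyloxy)-3,4-dimethoxyphenyl]-3-[4-(benzyloxy)-2,3-dimethoxyphenyl]propanoyl}oxazolidin-2-one, via sodium enolate 16 (not isolated)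
Conditions: NaN(SiMe3)2, THF, −78 °C; then 5, −78 to −30 °C
Reagents that add atoms: none
Why: Evans asymmetric alkylation: the chelated sodium Z-enolate is benzylated on the face opposite the 4-benzyl group of the auxiliary, which should set C3 as S, and the minor diastereomer is removable by chromatography.

**Step 12**
Reactants: 17 (S)-4-benzyl-3-{(S)-2-[2,5-bis(benzyloxy)-3,4-dimethoxyphenyl]-3-[4-(benzyloxy)-2,3-dimethoxyphenyl]propanoyl}oxazolidin-2-one
Product: 18 (S)-2-[2,5-bis(benzyloxy)-3,4-dimethoxyphenyl]-3-[4-(benzyloxy)-2,3-dimethoxyphenyl]propan-1-ol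
Conditions: LiBH4, H2O (1 equiv), Et2O/THF, 0 °C
Reagents that add atoms: none
Why: Reductive cleavage of the N-acyl oxazolidinone by hydride attack at the exocyclic carbonyl releases the primary alcohol and the auxiliary without enolizing the α-aryl centre.

**Step 13**
Reactants: 18 (S)-2-[2,5-bis(benzyloxy)-3,4-dimethoxyphenyl]-3-[4-(benzyloxy)-2,3-dimethoxyphenyl]propan-1-ol
Product: 19 (S)-2-[1-hydroxy-3-(4-hydroxy-2,3-dimethoxyphenyl)propan-2-yl]-5,6-dimethoxybenzene-1,4-diol
Conditions: H2 (1 atm), 10% Pd/C, EtOAc/MeOH, rt; filtered under argon, used at once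
Reagents that add atoms: none
Why: Hydrogenolysis of the three aryl benzyl ethers unmasks the ring A phenol and the ring B hydroquinone while leaving all C–C and alkyl C–O bonds intact; air is excluded because the hydroquinone autoxidizes.

**Step 14**
Reactants: 19 (S)-2-[1-hydroxy-3-(4-hydroxy-2,3-dimethoxyphenyl)propan-2-yl]-5,6-dimethoxybenzene-1,4-diol
Product: 22 (S)-5-(6-hydroxy-7,8-dimethoxychroman-3-yl)-2,3-dimethoxycyclohexa-2,5-diene-1,4-dione, via quinone phenol 20 (not isolated), via spirodienone 21 (not isolated)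
Conditions: PhI(OAc)2 (2.05 equiv), (CF3)2CHOH/CH2Cl2, −20 to 0 °C; then CF3CO2H, 0 °C to rt
Reagents that add atoms: none
Why: PhI(OAc)2 should first oxidize the ring B hydroquinone to the quinone 20 and then, by ligand exchange at the ring A hydroxyl, generate a phenoxenium equivalent that the primary hydroxyl traps at the para carbon C8a (new O1–C8a bond) to give spirodienone 21; acid then induces a dienone–phenol 1,2-shift of C4 from C8a to C4a (new C4–C4a bond), and loss of the C4a proton rearomatizes ring A to the free C6 phenol. The closest known reaction types are the oxidative spiro-etherification of 4-(3-hydroxypropyl)phenols with PhI(OAc)2 and the acid-promoted rearrangement of 4-alkoxy-4-alkylcyclohexadienones (p-quinol ethers) to hydroquinone monoethers by carbon migration. The oxolane ring closes 5-exo-trig onto C8a and is expanded to the dihydropyran ring of the chroman by the suprafacial 1,2-alkyl shift. No stereocentre is created in the product: the spiro carbon is transient, and C3 is neither origin nor terminus of the shift, so its S configuration from step 11 is retained. Only ring A reacts because ring B is by then a non-nucleophilic quinone, only C8a is within reach of the three-atom tether, C4 rather than O1 migrates because the O1 lone pair stabilizes the cation left at C8a, and the shift ends at C4a because only that terminus carries a hydrogen and can aromatize, whereas a shift to the methoxy-bearing C8 is reversible and unproductive.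

**Compound list**

1 | 2,3,4-trihydroxybenzaldehyde | O=Cc1ccc(O)c(O)c1O | starting material
2 | 4-(benzyloxy)-2,3-dihydroxybenzaldehyde | O=Cc1ccc(OCc2ccccc2)c(O)c1O | intermediate
3 | 4-(benzyloxy)-2,3-dimethoxybenzaldehyde | O=Cc1ccc(OCc2ccccc2)c(OC)c1OC | intermediate
4 | [4-(benzyloxy)-2,3-dimethoxyphenyl]methanol | OCc1ccc(OCc2ccccc2)c(OC)c1OC | intermediate
5 | 1-(benzyloxy)-4-(bromomethyl)-2,3-dimethoxybenzene | BrCc1ccc(OCc2ccccc2)c(OC)c1OC | intermediate
6 | 4-(benzyloxy)-2,3-dimethoxyphenyl formate (not isolated) | O=COc1ccc(OCc2ccccc2)c(OC)c1OC | intermediate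
7 | 4-(benzyloxy)-2,3-dimethoxyphenol | Oc1ccc(OCc2ccccc2)c(OC)c1OC | intermediate
8 | 1,4-bis(benzyloxy)-2,3-dimethoxybenzene | COc1c(OCc2ccccc2)ccc(OCc2ccccc2)c1OC | intermediate
9 | 1,4-bis(benzyloxy)-5-bromo-2,3-dimethoxybenzene | COc1c(OCc2ccccc2)cc(Br)c(OCc2ccccc2)c1OC | intermediate
10 | (2-tert-butoxy-2-oxoethyl)zinc bromide | Br[Zn]CC(=O)OC(C)(C)C | starting material
11 | tert-butyl 2-[2,5-bis(benzyloxy)-3,4-dimethoxyphenyl]acetate | CC(C)(C)OC(=O)Cc1cc(OCc2ccccc2)c(OC)c(OC)c1OCc1ccccc1 | intermediate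
12 | 2-[2,5-bis(benzyloxy)-3,4-dimethoxyphenyl]acetic acid | OC(=O)Cc1cc(OCc2ccccc2)c(OC)c(OC)c1OCc1ccccc1 | intermediate
13 | (S)-4-benzyloxazolidin-2-one | O=C1OC[C@H](Cc2ccccc2)N1 | starting material
14 | 2-[2,5-bis(benzyloxy)-3,4-dimethoxyphenyl]acetic pivalic anhydride (not isolated) | CC(C)(C)C(=O)OC(=O)Cc1cc(OCc2ccccc2)c(OC)c(OC)c1OCc1ccccc1 | intermediate
15 | (S)-4-benzyl-3-{2-[2,5-bis(benzyloxy)-3,4-dimethoxyphenyl]acetyl}oxazolidin-2-one | O=C1OC[C@H](Cc2ccccc2)N1C(=O)Cc3cc(OCc4ccccc4)c(OC)c(OC)c3OCc5ccccc5 | intermediate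
16 | sodium (Z)-enolate of 15 (not isolated) | [Na+].[O-]/C(N1C(=O)OC[C@@H]1Cc1ccccc1)=C\c1cc(OCc2ccccc2)c(OC)c(OC)c1OCc1ccccc1 | intermediate
17 | (S)-4-benzyl-3-{(S)-2-[2,5-bis(benzyloxy)-3,4-dimethoxyphenyl]-3-[4-(benzyloxy)-2,3-dimethoxyphenyl]propanoyl}oxazolidin-2-one | O=C1OC[C@H](Cc2ccccc2)N1C(=O)[C@@H](Cc3ccc(OCc4ccccc4)c(OC)c3OC)c5cc(OCc6ccccc6)c(OC)c(OC)c5OCc7ccccc7 | intermediate
18 | (S)-2-[2,5-bis(benzyloxy)-3,4-dimethoxyphenyl]-3-[4-(benzyloxy)-2,3-dimethoxyphenyl]propan-1-ol | OC[C@@H](Cc1ccc(OCc2ccccc2)c(OC)c1OC)c1cc(OCc2ccccc2)c(OC)c(OC)c1OCc1ccccc1 | intermediate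
19 | (S)-2-[1-hydroxy-3-(4-hydroxy-2,3-dimethoxyphenyl)propan-2-yl]-5,6-dimethoxybenzene-1,4-diol | OC[C@@H](Cc1ccc(O)c(OC)c1OC)c1cc(O)c(OC)c(OC)c1O | intermediate
20 | (S)-5-[1-hydroxy-3-(4-hydroxy-2,3-dimethoxyphenyl)propan-2-yl]-2,3-dimethoxycyclohexa-2,5-diene-1,4-dione (not isolated) | OC[C@@H](Cc1ccc(O)c(OC)c1OC)C1=CC(=O)C(OC)=C(OC)C1=O | intermediate
21 | (3S)-3-(4,5-dimethoxy-3,6-dioxocyclohexa-1,4-dien-1-yl)-6,7-dimethoxy-1-oxaspiro[4.5]deca-6,9-dien-8-one, spiro centre unassigned (not isolated) | COC1=C(OC)C2(C=CC1=O)C[C@H](CO2)C1=CC(=O)C(OC)=C(OC)C1=O | intermediate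
22 | (S)-5-(6-hydroxy-7,8-dimethoxychroman-3-yl)-2,3-dimethoxycyclohexa-2,5-diene-1,4-dione | COC1=C(OC)C(=O)C([C@H]2COc3c(cc(O)c(OC)c3OC)C2)=CC1=O | target

**Step count and risks**

Total steps: 14. Longest linear sequence: 12 (steps 1, 2, 5–14).

Steps most likely to fail:

1. Step 14. Possible failures are migration of O1 in place of C4, acid-induced breakdown of the quinone-bearing dienone, and over-oxidation of the newly formed chromanol by residual oxidant. The fallback builds the chroman without a rearrangement; it sets out from phenol 7 and acid 12 and comes back at target 22. Magnesium-mediated ortho-formylation of 7 (MgCl2, Et3N, paraformaldehyde, MeCN, reflux) would give 5-(benzyloxy)-2-hydroxy-3,4-dimethoxybenzaldehyde F1, in which the oxygen destined to be O1 already sits on C8a. Perkin condensation of F1 with 12 (Ac2O, Et3N, heat) would give 6-(benzyloxy)-3-[2,5-bis(benzyloxy)-3,4-dimethoxyphenyl]-7,8-dimethoxy-2H-chromen-2-one F2. Reduction with i-Bu2AlH would give (Z)-3-[5-(benzyloxy)-2-hydroxy-3,4-dimethoxyphenyl]-2-[2,5-bis(benzyloxy)-3,4-dimethoxyphenyl]prop-2-en-1-ol F3, and Mitsunobu cyclodehydration (PPh3, DIAD) would give 6-(benzyloxy)-3-[2,5-bis(benzyloxy)-3,4-dimethoxyphenyl]-7,8-dimethoxy-2H-chromene F4. Asymmetric hydrogenation with a chiral iridium phosphine–oxazoline catalyst, [Ir(cod)(L)]B[3,5-(CF3)2C6H3]4 with the ligand enantiomer chosen for the S product, would give (S)-6-(benzyloxy)-3-[2,5-bis(benzyloxy)-3,4-dimethoxyphenyl]-7,8-dimethoxychroman F5. Hydrogenolysis (H2, Pd/C) would give (S)-2-(6-hydroxy-7,8-dimethoxychroman-3-yl)-5,6-dimethoxybenzene-1,4-diol F6, and Ag2O in Et2O should oxidize only the hydroquinone ring to give 22.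

2. Step 11. Possible failures are loss of the labile benzylic bromide by ionization, incomplete alkylation of the hindered α-aryl enolate, and partial epimerization of the α-aryl centre. The fallback replaces auxiliary control by catalytic asymmetric hydrogenation; it sets out from acid 12 and aldehyde 3 and comes back at alcohol 18. Perkin condensation (Ac2O, Et3N, heat) would give (E)-3-[4-(benzyloxy)-2,3-dimethoxyphenyl]-2-[2,5-bis(benzyloxy)-3,4-dimethoxyphenyl]acrylic acid F7. Hydrogenation with a chiral iridium spiro phosphine–oxazoline catalyst (H2, Et3N, MeOH), as used for α-arylcinnamic acids, would give (S)-3-[4-(benzyloxy)-2,3-dimethoxyphenyl]-2-[2,5-bis(benzyloxy)-3,4-dimethoxyphenyl]propanoic acid F8. Reduction with BH3·THF would give 18; steps 3, 4 and 10 are then not needed.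

3. Step 8. Possible failures are slow oxidative addition of the electron-rich ortho-alkoxy aryl bromide and competing protodebromination. The fallback installs the two-carbon chain by a sigmatropic route; it sets out from phenol 7 and comes back at acid 12. O-Allylation (allyl bromide, K2CO3) would give 1-(allyloxy)-4-(benzyloxy)-2,3-dimethoxybenzene F9. Aromatic Claisen rearrangement (N,N-diethylaniline, 190 °C) to the only free ortho position would give 6-allyl-4-(benzyloxy)-2,3-dimethoxyphenol F10, and benzylation would give 1-allyl-2,5-bis(benzyloxy)-3,4-dimethoxybenzene F11. Lemieux–Johnson cleavage (OsO4 cat., NaIO4, 2,6-lutidine, dioxane/H2O) would give 2-[2,5-bis(benzyloxy)-3,4-dimethoxyphenyl]acetaldehyde F12, and Pinnick oxidation (NaClO2, NaH2PO4, 2-methyl-2-butene) would give 12.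

**Further compounds**

F1 | step 14 | 5-(benzyloxy)-2-hydroxy-3,4-dimethoxybenzaldehyde | O=Cc1cc(OCc2ccccc2)c(OC)c(OC)c1O
F2 | step 14 | 6-(benzyloxy)-3-[2,5-bis(benzyloxy)-3,4-dimethoxyphenyl]-7,8-dimethoxy-2H-chromen-2-one | O=C1Oc2c(OC)c(OC)c(OCc3ccccc3)cc2C=C1c1cc(OCc2ccccc2)c(OC)c(OC)c1OCc1ccccc1
F3 | step 14 | (Z)-3-[5-(benzyloxy)-2-hydroxy-3,4-dimethoxyphenyl]-2-[2,5-bis(benzyloxy)-3,4-dimethoxyphenyl]prop-2-en-1-ol | OC/C(=C\c1cc(OCc2ccccc2)c(OC)c(OC)c1O)c1cc(OCc2ccccc2)c(OC)c(OC)c1OCc1ccccc1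
F4 | step 14 | 6-(benzyloxy)-3-[2,5-bis(benzyloxy)-3,4-dimethoxyphenyl]-7,8-dimethoxy-2H-chromene | COc1c(OC)c(OCc2ccccc2)cc2C=C(COc12)c1cc(OCc2ccccc2)c(OC)c(OC)c1OCc1ccccc1
F5 | step 14 | (S)-6-(benzyloxy)-3-[2,5-bis(benzyloxy)-3,4-dimethoxyphenyl]-7,8-dimethoxychroman | COc1c(OC)c(OCc2ccccc2)cc2C[C@H](COc12)c1cc(OCc2ccccc2)c(OC)c(OC)c1OCc1ccccc1
F6 | step 14 | (S)-2-(6-hydroxy-7,8-dimethoxychroman-3-yl)-5,6-dimethoxybenzene-1,4-diol | COc1c(OC)c(O)cc2C[C@H](COc12)c1cc(O)c(OC)c(OC)c1O
F7 | step 11 | (E)-3-[4-(benzyloxy)-2,3-dimethoxyphenyl]-2-[2,5-bis(benzyloxy)-3,4-dimethoxyphenyl]acrylic acid | OC(=O)/C(=C/c1ccc(OCc2ccccc2)c(OC)c1OC)c1cc(OCc2ccccc2)c(OC)c(OC)c1OCc1ccccc1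
F8 | step 11 | (S)-3-[4-(benzyloxy)-2,3-dimethoxyphenyl]-2-[2,5-bis(benzyloxy)-3,4-dimethoxyphenyl]propanoic acid | OC(=O)[C@@H](Cc1ccc(OCc2ccccc2)c(OC)c1OC)c1cc(OCc2ccccc2)c(OC)c(OC)c1OCc1ccccc1
F9 | step 8 | 1-(allyloxy)-4-(benzyloxy)-2,3-dimethoxybenzene | C=CCOc1ccc(OCc2ccccc2)c(OC)c1OC
F10 | step 8 | 6-allyl-4-(benzyloxy)-2,3-dimethoxyphenol | C=CCc1cc(OCc2ccccc2)c(OC)c(OC)c1O
F11 | step 8 | 1-allyl-2,5-bis(benzyloxy)-3,4-dimethoxybenzene | C=CCc1cc(OCc2ccccc2)c(OC)c(OC)c1OCc1ccccc1
F12 | step 8 | 2-[2,5-bis(benzyloxy)-3,4-dimethoxyphenyl]acetaldehyde | O=CCc1cc(OCc2ccccc2)c(OC)c(OC)c1OCc1ccccc1
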